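**Strategy.** Numbering the cycloheptane C1 (CH–OAng), C2 (lactone CH–O), C3 (ring-fusion CH), C4 (CH2), C5 (CHOH), C6 (CHCH3), C7 (acyl carbinol), the ring is cut at C5–C6 and C1–C7. The key step exploits the cis-1,4-dioxygenation of C1/C5 and the oxygen on C2: C1–C5 is the carbon arc of a 2-methoxypyrylium-5-olate, made by oxidative dearomatisation of furfuryl alcohol, whose ring oxygen ties C1 to C5. Its cycloaddition with a chiral (Z)-propenyl ether (C6, C7) forges both bonds and the carbocycle and sets C1 and C6; the bridged ketal later opens to the C1 hydroxyl and a C5 ketone.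

Key step: step 5

Assumption: (S)-1-(naphthalen-1-yl)ethanol, methyl 2-bromopropanoate, 1-methoxybut-2-yne and angelic acid are taken as commercial. Remark: the locants C1–C7 of the overview also number the 8-oxabicyclo[3.2.1]octane intermediates (O8 is the bridging oxygen; exo = on the side of O8, endo = on the side of the C2–C4 bridge).

Step 1
Reactants: 1 furfuryl alcohol (furan-2-ylmethanol)
Product: 2 6-hydroxy-2H-pyran-3(6H)-one (racemic hemiacetal)
Conditions: mCPBA, CH2Cl2, 0 °C → rt
Reagents that add atoms: mCPBA (3-chloroperoxybenzoic acid), O=C(OO)c1cccc(Cl)c1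
Why: Achmatowicz rearrangement, in which oxidation of the furan next to the carbinol, opening to the ene-dione and hemiacetal closure give the pyranone; the hemiacetal centre is erased in step 2.

Step 2
Reactants: 2 6-hydroxy-2H-pyran-3(6H)-one
Product: 4 5-(tert-butyldimethylsilyloxy)-2H-pyran-2-one, via 2H-pyran-2,5(6H)-dione 3 (not isolated)
Conditions: TEMPO (10 mol %), PhI(OAc)2, CH2Cl2, rt; then i-Pr2NEt, TBSOTf, −78 → 0 °C
Reagents that add atoms: tert-butyldimethylsilyl triflate (TBSOTf), C[Si](C)(OS(=O)(=O)C(F)(F)F)C(C)(C)C
Why: oxoammonium oxidation of the lactol to the lactone, after which the methylene between ring oxygen and ketone enolises easily and O-silylation should give the 2-pyranone silyl ether; no stereocentre.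

Step 3
Reactants: 5 (S)-1-(naphthalen-1-yl)ethanol; 6 allyl bromide
Product: 7 1-[(1S)-1-(prop-2-en-1-yloxy)ethyl]naphthalene
Conditions: NaH, THF/DMF, 0 °C → rt
Reagents that add atoms: none
Why: Williamson ether synthesis at oxygen, which leaves the carbinol stereocentre untouched.

Step 4
Reactants: 7 1-[(1S)-1-(prop-2-en-1-yloxy)ethyl]naphthalene
Product: 8 1-[(1S)-1-{[(1Z)-prop-1-en-1-yl]oxy}ethyl]naphthalene
Conditions: KOtBu (0.3 equiv), DMSO, rt
Reagents that add atoms: none
Why: base-mediated allyl-to-propenyl ether isomerisation through the potassium-bridged cisoid allyl anion, which should give the (Z)-enol ether.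

Step 5
Reactants: 4 5-(tert-butyldimethylsilyloxy)-2H-pyran-2-one; 8 1-[(1S)-1-{[(1Z)-prop-1-en-1-yl]oxy}ethyl]naphthalene
Product: 11 (1R,5R,6R,7S)-5-methoxy-6-methyl-7-[(1S)-1-(naphthalen-1-yl)ethoxy]-8-oxabicyclo[3.2.1]oct-3-en-2-one (6-methyl/7-alkoxy both endo), via pyrylium triflate 9 (not isolated), via oxidopyrylium ylide 10 (not isolated)
Conditions: 4 (1.5 equiv), MeOTf, 2,6-di-tert-butyl-4-methylpyridine (10 mol %), CH2Cl2, 40 °C; evaporate; then 8, CsF, CH2Cl2/MeCN, 0 °C → rt
Reagents that add atoms: methyl triflate (MeOTf), COS(=O)(=O)C(F)(F)F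
Why: Proposed new method: O-methylation of the pyranone carbonyl should give pyrylium salt 9 and fluoride desilylation the aromatic zwitterion 10, whose future C1 (CH next to the olate, nucleophilic) and future C5 (methoxy-bearing, carboxonium-like, electrophilic) add suprafacially to the enol ether in one asynchronous thermal [5+2] (π4s+π2s) cycloaddition, the nucleophilic methyl-bearing carbon of 8 bonding to C5 and the oxygen-bearing carbon to C1; the closest known reaction types are the fluoride-triggered generation and alkene cycloadditions of 4-methoxy-3-oxidopyrylium from O-methylated silyloxy-4-pyranones and the cycloadditions of 1-methoxy-2-benzopyrylium-4-olates with vinyl ethers. The cycloheptenone and the oxolane ring close in the same cycloaddition, so only orbital symmetry governs closure and the oxygen bridge is necessarily cis. C1 and C5 follow from suprafacial addition, and C6 and C7 from retention of the (Z)-geometry with the alkoxy group endo (attraction between the ether oxygen and the cationic ring, as for vinyl ethers with 3-oxidopyrylium), which places the C6 methyl endo. The absolute sense should come from the (S)-1-naphthylethyl group: in the s-trans enol ether with the carbinol hydrogen eclipsing the vinyl C–H, the naphthyl group covers one face and the ylide adds to the Re,Re face. The step needs regioselectivity (expected from the polarisation that the methoxy group imposes on the ylide), endo selectivity and π-facial selectivity; all stereoisomeric adducts are diastereomers and would be removed by chromatography.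

Step 6
Reactants: 11 (1R,5R,6R,7S)-5-methoxy-6-methyl-7-[(1S)-1-(naphthalen-1-yl)ethoxy]-8-oxabicyclo[3.2.1]oct-3-en-2-one
Product: 12 3-iodo-5-methoxy-6-endo-methyl-7-endo-[(1S)-1-(naphthalen-1-yl)ethoxy]-8-oxabicyclo[3.2.1]oct-3-en-2-one (core as in 11)
Conditions: I2, pyridine, CH2Cl2, rt
Reagents that add atoms: iodine, II
Why: α-iodination of the cyclic enone by conjugate addition of pyridine, iodination of the enolate and elimination; stereocentres are untouched.

Step 7
Reactants: 12 the 3-iodo enone; 13 methyl 2-bromopropanoate (racemic)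
Product: 15 methyl 2-[5-methoxy-6-endo-methyl-7-endo-{(1S)-1-(naphthalen-1-yl)ethoxy}-2-oxo-8-oxabicyclo[3.2.1]oct-3-en-3-yl]propanoate (core as in 11; both epimers at the propanoate α-carbon), via Reformatsky reagent 14 (not isolated)
Conditions: 13, Zn dust (TMSCl-activated), THF, 40 °C; then 12, Pd(dba)2 (5 mol %), XPhos (10 mol %), THF, rt → 50 °C
Reagents that add atoms: none
Why: Negishi-type coupling of a zinc ester enolate (Reformatsky reagent) with the vinyl iodide after oxidative addition to zerovalent palladium; the new α-centre forms as both epimers and is corrected in step 9.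

Step 8
Reactants: 15 the C3-substituted enone ester
Product: 18 tricyclic lactone: 7-endo-hydroxy-5-methoxy-6-endo-methyl-8-oxabicyclo[3.2.1]octane carrying a cis γ-lactone on the endo face across C2–C3 (both α-methyl epimers), via saturated ketone 16 (not isolated), via hydroxy ester 17 (not isolated)
Conditions: H2 (1 atm), Pd/C, EtOAc, rt; filter; then NaBH4, CeCl3·7H2O, MeOH, −40 °C → rt; K2CO3, rt
Reagents that add atoms: none
Why: hydrogen should add to the C3=C4 alkene from the exo face (the endo face is covered by the C6 methyl and the C7 substituent), setting C3 with its side chain endo while the naphthylethyl ether is hydrogenolysed, and Luche reduction then delivers hydride to the C2 ketone from the same exo face before C3 can epimerise, so the endo C2 alkoxide closes the cis-fused γ-lactone.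

Step 9
Reactants: 18 the lactone epimer mixture
Product: 19 the same tricyclic lactone as a single epimer, lactone α-carbon (R), methyl on the concave face cis to the C3–C4 bond
Conditions: LiN(iPr)2 (3 equiv), THF, −78 °C; then AcOH, −78 °C
Reagents that add atoms: none
Why: kinetic protonation of the lactone enolate (the C7 alkoxide is carried along) on the convex face of the cis-fused lactone should leave the α-methyl on the concave face, and both epimers of 18 converge.

Step 10
Reactants: 19 the single-epimer hydroxy lactone
Product: 20 the corresponding C7 ketone (5-methoxy-6-endo-methyl-7-oxo tricyclic lactone)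
Conditions: Dess–Martin periodinane, NaHCO3, CH2Cl2, rt
Reagents that add atoms: none
Why: Dess–Martin oxidation of the only free (secondary) hydroxyl under buffered, non-epimerising conditions, so the C6 centre next to the new ketone is kept.

Step 11
Reactants: 21 1-methoxybut-2-yne
Product: 22 1-methoxybuta-1,2-diene (racemic axis)
Conditions: KOtBu (0.2 equiv), 70 °C, then distil
Reagents that add atoms: none
Why: base-catalysed propargyl-to-allenyl ether isomerisation, which stops at the conjugation-stabilised alkoxyallene.

Step 12
Reactants: 20 the C7 ketone; 22 1-methoxybuta-1,2-diene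
Product: 24 7-endo-hydroxy-7-exo-(1-methoxybuta-1,2-dien-1-yl) tricyclic lactone (allene axis unassigned), via lithioallene 23 (not isolated)
Conditions: 22, n-BuLi, THF, −40 °C; then 20, −78 °C; H2O
Reagents that add atoms: none
Why: 1,2-addition of an α-lithiated alkoxyallene (acyl anion equivalent of the but-2-enoyl group) to the strained five-ring ketone, which should outpace attack on the lactone and occur from the exo face (the endo face is covered by the C2–C4 bridge and its lactone), so C7 carries the hydroxyl endo and the carbon chain exo.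

Step 13
Reactants: 24 the allenyl carbinol
Product: 25 (3R,3aS,6R,7S,8S,8aR)-configured 7-[(2E)-but-2-enoyl]-7,8-dihydroxy-3,6-dimethylhexahydro-2H-cyclohepta[b]furan-2,5(3H)-dione (C5 ketone, free C1 and C7 hydroxyls; may rest partly as its bridged hemiketal)
Conditions: HCl (0.5 M), THF/H2O, 0 °C → rt
Reagents that add atoms: water, O
Why: acid hydrolysis of the methoxyallene gives the (E)-enone (thermodynamic geometry) and hydrolysis of the bridged methyl ketal through the ring-opened methoxycarbenium ion gives the C5 ketone while the C1–O bond is never broken, so the C1 hydroxyl keeps its configuration.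

Step 14
Reactants: 25 the dihydroxy diketone; 26 angelic acid ((2Z)-2-methylbut-2-enoic acid)
Product: 28 the C1 angelate of 25 (5-oxo analogue of the target), via mixed anhydride 27 (not isolated)
Conditions: 26, 2,4,6-trichlorobenzoyl chloride, Et3N, toluene, rt; then 25, DMAP, 60 °C
Reagents that add atoms: none
Why: Yamaguchi esterification, which should acylate the only secondary hydroxyl (C1; the C7 hydroxyl is tertiary) and is known to transfer angelic acid without isomerisation to the tiglate.

Step 15
Reactants: 28 the angelate ketone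
Product: 29 target, (3R,3aS,5R,6S,7S,8S,8aR)-7-[(2E)-but-2-enoyl]-5,7-dihydroxy-3,6-dimethyl-2-oxooctahydro-2H-cyclohepta[b]furan-8-yl (2Z)-2-methylbut-2-enoate
Conditions: Me4NBH(OAc)3, MeCN/AcOH, −30 °C
Reagents that add atoms: none
Why: Evans–Saksena reduction, in which the C7 hydroxyl binds boron and delivers hydride through a six-membered chair to the β-hydroxy ketone at C5 to give the 1,3-anti diol (C5 hydroxyl trans to the C7 hydroxyl), while the conjugated α-quaternary enone, the esters and the lactone should not react.

**Compound list**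

1 | furfuryl alcohol | OCc1ccco1 | starting material
2 | 6-hydroxy-2H-pyran-3(6H)-one (racemic) | O=C1C=CC(O)OC1 | intermediate
3 | 2H-pyran-2,5(6H)-dione | O=C1C=CC(=O)CO1 | intermediate
4 | 5-(tert-butyldimethylsilyloxy)-2H-pyran-2-one | O=C1C=CC(O[Si](C)(C)C(C)(C)C)=CO1 | intermediate
5 | (S)-1-(naphthalen-1-yl)ethanol | C[C@H](O)c1cccc2ccccc12 | starting material
6 | allyl bromide | C=CCBr | starting material
7 | 1-[(1S)-1-(prop-2-en-1-yloxy)ethyl]naphthalene | C=CCO[C@@H](C)c1cccc2ccccc12 | intermediate
8 | 1-[(1S)-1-{[(1Z)-prop-1-en-1-yl]oxy}ethyl]naphthalene | C/C=C\O[C@@H](C)c1cccc2ccccc12 | intermediate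
9 | 5-(tert-butyldimethylsilyloxy)-2-methoxypyrylium triflate | COc1ccc(O[Si](C)(C)C(C)(C)C)c[o+]1.[O-]S(=O)(=O)C(F)(F)F | intermediate
10 | 2-methoxypyrylium-5-olate (6-methoxy-3-oxidopyrylium) | COc1ccc([O-])c[o+]1 | intermediate
11 | (1R,5R,6R,7S)-5-methoxy-6-methyl-7-[(1S)-1-(naphthalen-1-yl)ethoxy]-8-oxabicyclo[3.2.1]oct-3-en-2-one | O=C1C=C[C@@]2(OC)O[C@@H]1[C@@H](O[C@@H](C)c3cccc4ccccc34)[C@H]2C | intermediate
12 | 3-iodo derivative of 11 | O=C1C(I)=C[C@@]2(OC)O[C@@H]1[C@@H](O[C@@H](C)c3cccc4ccccc34)[C@H]2C | intermediate
13 | methyl 2-bromopropanoate (racemic) | CC(Br)C(=O)OC | starting material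
14 | bromo(1-methoxy-1-oxopropan-2-yl)zinc | CC([Zn]Br)C(=O)OC | intermediate
15 | methyl 2-(bicyclic enone-3-yl)propanoate, both α-epimers | O=C1C(C(C)C(=O)OC)=C[C@@]2(OC)O[C@@H]1[C@@H](O[C@@H](C)c3cccc4ccccc34)[C@H]2C | intermediate
16 | methyl 2-[7-endo-hydroxy-5-methoxy-6-endo-methyl-2-oxo-8-oxabicyclo[3.2.1]octan-3-endo-yl]propanoate, both α-epimers | O=C1[C@H](C(C)C(=O)OC)C[C@@]2(OC)O[C@@H]1[C@@H](O)[C@H]2C | intermediate
17 | 2-endo-hydroxy analogue of 16 | O[C@@H]1[C@H](C(C)C(=O)OC)C[C@@]2(OC)O[C@@H]1[C@@H](O)[C@H]2C | intermediate
18 | tricyclic hydroxy lactone, both α-methyl epimers | O=C1O[C@@H]2[C@H](C1C)C[C@@]3(OC)O[C@@H]2[C@@H](O)[C@H]3C | intermediate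
19 | tricyclic hydroxy lactone, α-carbon (R) | O=C1O[C@@H]2[C@H]([C@H]1C)C[C@@]3(OC)O[C@@H]2[C@@H](O)[C@H]3C | intermediate
20 | tricyclic C7 ketone | O=C1O[C@@H]2[C@H]([C@H]1C)C[C@@]3(OC)O[C@@H]2C(=O)[C@H]3C | intermediate
21 | 1-methoxybut-2-yne | COCC#CC | starting material
22 | 1-methoxybuta-1,2-diene | COC=C=CC | intermediate
23 | 1-lithio-1-methoxybuta-1,2-diene | [Li]C(OC)=C=CC | intermediate
24 | 7-endo-hydroxy-7-exo-(1-methoxybuta-1,2-dien-1-yl) tricyclic lactone | O=C1O[C@@H]2[C@H]([C@H]1C)C[C@@]3(OC)O[C@@H]2[C@](O)(C(OC)=C=CC)[C@H]3C | intermediate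
25 | 7-[(2E)-but-2-enoyl]-7,8-dihydroxy-3,6-dimethylhexahydro-2H-cyclohepta[b]furan-2,5(3H)-dione | O[C@H]1[C@@H]2OC(=O)[C@H](C)[C@@H]2CC(=O)[C@H](C)[C@@]1(O)C(=O)/C=C/C | intermediate
26 | angelic acid | C/C=C(/C)C(=O)O | starting material
27 | angelic 2,4,6-trichlorobenzoic anhydride | C/C=C(/C)C(=O)OC(=O)c1c(Cl)cc(Cl)cc1Cl | intermediate
28 | C1 angelate of 25 | C/C=C(/C)C(=O)O[C@H]1[C@@H]2OC(=O)[C@H](C)[C@@H]2CC(=O)[C@H](C)[C@@]1(O)C(=O)/C=C/C | intermediate
29 | CNP0183494.1 | C/C=C(/C)C(=O)O[C@H]1[C@@H]2OC(=O)[C@H](C)[C@@H]2C[C@@H](O)[C@H](C)[C@@]1(O)C(=O)/C=C/C | target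

**Step count.** 15 steps in total; longest linear sequence 12 steps (steps 1, 2, 5–10, 12–15, from furfuryl alcohol).

**Steps most likely to fail**

Step 5 (proposed new method, highest risk): the ylide may not form cleanly (C-methylation of 4, or desilylation of 9 followed by dimerisation of 10), or it may add to 8 in the reverse orientation. The fallback sets out from 8 and returns at 11, generating 10 by the known carbenoid route to alkoxy-substituted carbonyl ylides. Commercial methyl hydrogen maleate would be converted with ClCO2Et/Et3N (THF, −20 °C) into ethyl carbonic (2Z)-4-methoxy-4-oxobut-2-enoic anhydride F1. Inverse addition of this to diazomethane (Et2O, −30 °C, to keep dipolar addition to the alkene behind acylation) would give methyl (2Z)-5-diazo-4-oxopent-2-enoate F2. Slow addition of the diazoketone to 8 with Rh2(OAc)4 (1 mol %) and Yb(OTf)3 (10 mol %) in CH2Cl2 would form 10 by attack of the cis ester carbonyl on the rhodium carbenoid, at a stationary concentration too low for dimerisation. The Lewis-acid-bound ylide should add to the enol ether in the inverse-demand orientation established for 1-methoxy-2-benzopyrylium-4-olates and vinyl ethers, giving 11.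

Step 15: hydride may also be delivered from the C7 hydroxyl to the neighbouring enone carbonyl through a five-membered arrangement, so that chemoselectivity is lost. The fallback sets out from 28 and returns at 29. Both ketones would be reduced on purpose with excess Me4NBH(OAc)3 to give the C1 angelate of the C5 alcohol whose but-2-enoyl carbonyl is reduced to the allylic alcohol (carbinol configuration unassigned) F6; its C5 centre is still set by the directed delivery. MnO2 (CH2Cl2, rt) would then re-oxidise only the allylic alcohol and leave the saturated C5 alcohol untouched, giving 29.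

Step 9: protonation of the lactone enolate may show poor facial selectivity, or the product may drift toward the convex-methyl epimer. The fallback sets out from 18 and returns at 19, setting the centre by hydrogenation instead. The enolate of 18 (LiN(iPr)2, THF, −78 °C) would be selenenylated on the convex face with PhSeCl to give the α-methyl-α-(phenylselanyl) lactone F3. H2O2 (CH2Cl2, 0 °C) would give the selenoxide F4, which should eliminate syn toward the cis-disposed C3–H to give the tetrasubstituted butenolide F5. Hydrogenation of the butenolide (H2, Rh/Al2O3, EtOAc, 50 bar) from the exo, convex face would deliver the C3 and the α-hydrogen cis and give 19.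

Further compounds
F1 | step 5 | ethyl carbonic (2Z)-4-methoxy-4-oxobut-2-enoic anhydride | CCOC(=O)OC(=O)/C=C\C(=O)OC
F2 | step 5 | methyl (2Z)-5-diazo-4-oxopent-2-enoate | COC(=O)/C=C\C(=O)C=[N+]=[N-]
F3 | step 9 | α-methyl-α-(phenylselanyl) derivative of lactone 18 (selenium on the convex face) | O=C1O[C@@H]2[C@H]([C@]1(C)[Se]c4ccccc4)C[C@@]3(OC)O[C@@H]2[C@@H](O)[C@H]3C
F4 | step 9 | selenoxide of F3 | O=C1O[C@@H]2[C@H]([C@]1(C)[Se](=O)c4ccccc4)C[C@@]3(OC)O[C@@H]2[C@@H](O)[C@H]3C
F5 | step 9 | tetrasubstituted butenolide (alkene between C3 and the lactone α-carbon) | O=C1O[C@@H]2C(=C1C)C[C@@]3(OC)O[C@@H]2[C@@H](O)[C@H]3C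
F6 | step 15 | target with the but-2-enoyl carbonyl reduced to the allylic alcohol (carbinol configuration unassigned) | C/C=C(/C)C(=O)O[C@H]1[C@@H]2OC(=O)[C@H](C)[C@@H]2C[C@@H](O)[C@H](C)[C@@]1(O)C(O)/C=C/C
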